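**Retrosynthetic overview**
- The plan rests on ring A. C6(OMe)–C7(OH) is a methoxyacetyl unit, C8(OMe) is a methoxymethyl group on C8a of a finished ring C, and C5(OH) is an ester carbon on C4a.
- Ring A is disconnected at C7–C8 and C5–C6. A one-pot Claisen–Dieckmann condensation of a 2-methoxymethyl-4-pyranone-3-carboxylate with methyl methoxyacetate forms both bonds.
- The pyranone (ring C with ring B attached) comes from cyclodehydration of a 1,3,5-triketo ester. That ester is made by aroylating the dianion of symmetrical methyl bis(methoxyacetyl)acetate with the ring B Weinreb amide.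
- Ring order: ring B is bought, ring C is closed next, ring A last. Hydrogenolysis of the two ring B benzyl ethers finishes the route.

Key step: step 6

Remark: the target has no stereocentre. Methoxyacetyl chloride is taken as a further commercial building block. Compounds 6, 7 and 10 are drawn as keto forms although they should exist largely as chelated enols, so their C–H stereocentres are not defined.

**Step 1**
Reactants: 1 3,5-dihydroxy-4-methoxybenzoic acid
Product: 2 benzyl 3,5-bis(benzyloxy)-4-methoxybenzoate
Conditions: BnBr (3.3 equiv), K2CO3, DMF, 60 °C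
Reagents that add atoms: benzyl bromide, BrCc1ccccc1
Why: Williamson ether synthesis (SN2) on both phenoxides, with the carboxylate alkylated at the same time, should give the tribenzyl compound because the 4-methoxy group is inert.

**Step 2**
Reactants: 2 benzyl 3,5-bis(benzyloxy)-4-methoxybenzoate
Product: 3 3,5-bis(benzyloxy)-N,4-dimethoxy-N-methylbenzamide
Conditions: MeNH(OMe)·HCl, i-PrMgCl, THF, −20 to 0 °C
Reagents that add atoms: N,O-dimethylhydroxylamine hydrochloride, CNOC.Cl
Why: The chloromagnesium amide of N,O-dimethylhydroxylamine, formed in the flask, should displace benzyl oxide from the ester by acyl substitution (direct ester-to-Weinreb-amide aminolysis) without touching the aryl benzyl ethers.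

**Step 3**
Reactants: 4 methyl 4-methoxy-3-oxobutanoate (methyl 4-methoxyacetoacetate); 5 methoxyacetyl chloride
Product: 6 methyl 4-methoxy-2-(2-methoxyacetyl)-3-oxobutanoate
Conditions: MgCl2, pyridine, CH2Cl2, 0 °C to rt; then 1 M HCl
Reagents that add atoms: none
Why: Magnesium-mediated soft enolisation gives the chelated enolate of the β-keto ester, which should be C-acylated by the acid chloride (Claisen-type C-acylation), and the more acidic product stays bound as its magnesium chelate, which suppresses O-acylation and a second acylation.

**Step 4**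
Reactants: 6 methyl 4-methoxy-2-(2-methoxyacetyl)-3-oxobutanoate; 3 3,5-bis(benzyloxy)-N,4-dimethoxy-N-methylbenzamide
Product: 7 methyl 5-[3,5-bis(benzyloxy)-4-methoxyphenyl]-4-methoxy-2-(2-methoxyacetyl)-3,5-dioxopentanoate
Conditions: 6 (1.2 equiv), LiN(i-Pr)2 (2.5 equiv), THF, −78 to 0 °C; then 3, −78 to 0 °C; then cold 1 M HCl
Reagents that add atoms: none
Why: Double deprotonation gives the tricarbonylmethanide and then the terminal α-methoxy enolate, and this γ-carbon of the 1,3-dicarbonyl dianion should add to the amide (Weinreb ketone synthesis) to give a chelated adduct that releases the aryl ketone only on quench, while the equivalence of the two methoxyacetyl arms of 6 allows only one constitution.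

**Step 5**
Reactants: 7 methyl 5-[3,5-bis(benzyloxy)-4-methoxyphenyl]-4-methoxy-2-(2-methoxyacetyl)-3,5-dioxopentanoate
Product: 8 methyl 6-[3,5-bis(benzyloxy)-4-methoxyphenyl]-5-methoxy-2-(methoxymethyl)-4-oxo-4H-pyran-3-carboxylate
Conditions: p-TsOH·H2O (0.2 equiv), toluene, 4 Å MS, 80 °C
Reagents that add atoms: none
Why: In this acid-catalysed cyclodehydration of a 1,3,5-triketone to a 4-pyranone the enol oxygen of one outer ketone should add to the other outer ketone (6-exo-trig) and the hemiketal should lose water, whereas lactonisation onto the less electrophilic ester would need loss of methanol and is disfavoured under acid.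

**Step 6**
Reactants: 8 methyl 6-[3,5-bis(benzyloxy)-4-methoxyphenyl]-5-methoxy-2-(methoxymethyl)-4-oxo-4H-pyran-3-carboxylate; 9 methyl methoxyacetate
Product: 11 2-[3,5-bis(benzyloxy)-4-methoxyphenyl]-5,7-dihydroxy-3,6,8-trimethoxy-4H-chromen-4-one, via side-chain methoxyacetyl ketone 10 (not isolated)
Conditions: lithium 2,2,6,6-tetramethylpiperidide (1.1 equiv), THF, −78 °C; then 9 (4 equiv) and further lithium 2,2,6,6-tetramethylpiperidide (2.4 equiv), −78 to 0 °C; then 1 M HCl
Reagents that add atoms: none
Why: Proposed new method: the hindered amide removes a proton from the methoxymethyl group on pyranone C2 of 8, which is the vinylogous α-position of the C4 carbonyl and the γ-position of the C3 enoate, and the lithium dienolate is acylated by 9 to give ketone 10 (flavone bond C7–C8), which is deprotonated at once at C8. Further base, or proton shuttling by the lithium enolate of the excess 9, generates the enolate on the methoxymethyl side of the new ketone, and this carbon attacks the neighbouring ring ester in a 6-(enolendo)-exo-trig Dieckmann closure (flavone bond C5–C6), after which loss of methoxide and enolisation give the 5,7-diphenoxide of ring A. The closest known reaction types are the tandem Claisen–Dieckmann condensations of ortho-toluate anions with esters, the Staunton–Weinreb annulation and the Claisen-type cyclisation of polyketide triketo esters to phloroglucinols. No stereocentre is formed, and C6 and C8 arrive with their methoxy groups and C5 and C7 with their hydroxyl groups, so ring A needs no later adjustment. The step needs γ-deprotonation to win over addition of base or enolate to the pyranone, which the hindered amide at −78 °C and the fully substituted pyranone C2 and C6 positions secure, and it needs cross-acylation to win over self-condensation of 9, which metalation of the more acidic 8 before 9 is added and the chelating α-methoxy ester favour; the irreversible aromatisation pulls both equilibria forward and the reverse order of the two acylations would lead to the same ring.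

**Step 7**
Reactants: 11 2-[3,5-bis(benzyloxy)-4-methoxyphenyl]-5,7-dihydroxy-3,6,8-trimethoxy-4H-chromen-4-one
Product: 12 5,7,3',5'-tetrahydroxy-3,6,8,4'-tetramethoxyflavone
Conditions: H2 (1 atm), 10% Pd/C, EtOAc/MeOH, rt
Reagents that add atoms: none
Why: Heterogeneous palladium-catalysed hydrogenolysis should cleave the two benzylic C–O bonds selectively, because aryl methyl ethers and the tetrasubstituted C2=C3 bond of the chromone are not reduced at atmospheric pressure.

**Compound list**
1 | 3,5-dihydroxy-4-methoxybenzoic acid | COc1c(O)cc(C(=O)O)cc1O | starting material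
2 | benzyl 3,5-bis(benzyloxy)-4-methoxybenzoate | COc1c(OCc2ccccc2)cc(C(=O)OCc2ccccc2)cc1OCc1ccccc1 | intermediate
3 | 3,5-bis(benzyloxy)-N,4-dimethoxy-N-methylbenzamide | COc1c(OCc2ccccc2)cc(C(=O)N(C)OC)cc1OCc1ccccc1 | intermediate
4 | methyl 4-methoxy-3-oxobutanoate (methyl 4-methoxyacetoacetate) | COCC(=O)CC(=O)OC | starting material
5 | methoxyacetyl chloride | COCC(=O)Cl | starting material
6 | methyl 4-methoxy-2-(2-methoxyacetyl)-3-oxobutanoate | COCC(=O)C(C(=O)OC)C(=O)COC | intermediate
7 | methyl 5-[3,5-bis(benzyloxy)-4-methoxyphenyl]-4-methoxy-2-(2-methoxyacetyl)-3,5-dioxopentanoate | COCC(=O)C(C(=O)OC)C(=O)C(OC)C(=O)c1cc(OCc2ccccc2)c(OC)c(OCc2ccccc2)c1 | intermediate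
8 | methyl 6-[3,5-bis(benzyloxy)-4-methoxyphenyl]-5-methoxy-2-(methoxymethyl)-4-oxo-4H-pyran-3-carboxylate | COCc1oc(-c2cc(OCc3ccccc3)c(OC)c(OCc3ccccc3)c2)c(OC)c(=O)c1C(=O)OC | intermediate
9 | methyl methoxyacetate | COCC(=O)OC | starting material
10 | methyl 6-[3,5-bis(benzyloxy)-4-methoxyphenyl]-2-(1,3-dimethoxy-2-oxopropyl)-5-methoxy-4-oxo-4H-pyran-3-carboxylate (present as its lithium enolate, not isolated) | COCC(=O)C(OC)c1oc(-c2cc(OCc3ccccc3)c(OC)c(OCc3ccccc3)c2)c(OC)c(=O)c1C(=O)OC | intermediate
11 | 2-[3,5-bis(benzyloxy)-4-methoxyphenyl]-5,7-dihydroxy-3,6,8-trimethoxy-4H-chromen-4-one | COc1c(OCc2ccccc2)cc(-c2oc3c(OC)c(O)c(OC)c(O)c3c(=O)c2OC)cc1OCc1ccccc1 | intermediate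
12 | 5,7,3',5'-tetrahydroxy-3,6,8,4'-tetramethoxyflavone | COc1c(O)cc(-c2oc3c(OC)c(O)c(OC)c(O)c3c(=O)c2OC)cc1O | target

**Total step count:** 7
**Longest linear sequence:** 6 steps (steps 1, 2, 4, 5, 6, 7; step 3 is a one-step branch)

**Steps most likely to fail**

1. Step 6 (proposed new method).
 - What may go wrong: the excess base may enolise 9 and let it self-condense faster than the dienolate of 8 is acylated. The reaction may stall after the first acylation because the more acidic ketone quenches unreacted dienolate. Methoxide may add to the pyranone and open it.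
 - Fallback (sets out from 8, comes back at 11): the two bond formations are separated and the ester is replaced by an amide. Compound 8 is metalated with one equivalent of lithium 2,2,6,6-tetramethylpiperidide at −78 °C and acylated with commercial N-methoxy-N-methyl-2-methoxyacetamide. This is the acylation of a lithium dienolate by a Weinreb amide; the chelated adduct survives until the acid quench, so no enolisable ester and no acidic ketone are present while the C7–C8 bond forms, and ketone 10 is isolated. Compound 10 is then closed in a separate operation with a thermodynamic base (KOt-Bu in THF, or Mg(OMe)2 in MeOH). This is the base-mediated intramolecular Claisen condensation by which keto esters of the polyketide type are turned into 1,3-dihydroxyarenes, and it gives 11.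

2. Step 4.
 - What may go wrong: the second deprotonation of the tricarbonylmethanide may be incomplete. The α-methoxy carbanion may add only slowly to the electron-rich Weinreb amide, so that proton transfer and decomposition of the dianion compete.
 - Fallback (sets out from 4, 5 and 3, comes back at 8): only a monoanion is needed. Compound 4 is condensed with pyrrolidine to methyl (E)-4-methoxy-3-(pyrrolidin-1-yl)but-2-enoate F1. F1 is C-acylated with 5 (pyridine, CH2Cl2) to the push–pull enaminone methyl 4-methoxy-2-(2-methoxyacetyl)-3-(pyrrolidin-1-yl)but-2-enoate F2. F2 is deprotonated once with LiN(SiMe3)2 in THF at −78 °C and aroylated with 3 to methyl 5-[3,5-bis(benzyloxy)-4-methoxyphenyl]-4-methoxy-2-[2-methoxy-1-(pyrrolidin-1-yl)ethylidene]-3,5-dioxopentanoate F3. Aqueous HCl then closes F3 to 8 by addition of the aryl ketone enol oxygen to the enamine carbon and loss of pyrrolidine. Aroylation at the other methoxymethyl arm would lead to the same pyranone after hydrolysis. This is the established 4-pyranone synthesis from enaminones and acyl donors, and compound 7 is bypassed.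

3. Step 5.
 - What may go wrong: the aryl ketone enol may close on the ester with loss of methanol and give a 3-acyl-4-hydroxy-2-pyranone. Prolonged heating with acid may also cleave the benzyl ethers.
 - Fallback (sets out from 2 and from the enamino ester F1 of the preceding fallback, comes back at 8): ring C is built by a cycloaddition in which the ester cannot take part. Compound 2 undergoes a crossed Claisen condensation with the lithium enolate of tert-butyl methoxyacetate (LiN(i-Pr)2, THF, −78 °C) to give tert-butyl 3-[3,5-bis(benzyloxy)-4-methoxyphenyl]-2-methoxy-3-oxopropanoate F4. Acetone with trifluoroacetic anhydride and trifluoroacetic acid converts F4 into 6-[3,5-bis(benzyloxy)-4-methoxyphenyl]-5-methoxy-2,2-dimethyl-4H-1,3-dioxin-4-one F5. Heating F5 with F1 in toluene at 110 °C releases [3,5-bis(benzyloxy)-4-methoxybenzoyl](methoxy)ketene F6 by retro-hetero-Diels–Alder loss of acetone. The acylketene adds to the enamine in a [4+2] fashion to give methyl 6-[3,5-bis(benzyloxy)-4-methoxyphenyl]-5-methoxy-2-(methoxymethyl)-4-oxo-2-(pyrrolidin-1-yl)-3,4-dihydro-2H-pyran-3-carboxylate F7, which loses pyrrolidine to give 8.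

**Further compounds**
F0 | step 6 | none | none
F1 | step 4 | methyl (E)-4-methoxy-3-(pyrrolidin-1-yl)but-2-enoate | COC/C(N1CCCC1)=C\C(=O)OC
F2 | step 4 | methyl 4-methoxy-2-(2-methoxyacetyl)-3-(pyrrolidin-1-yl)but-2-enoate | COCC(=O)C(C(=O)OC)=C(COC)N1CCCC1
F3 | step 4 | methyl 5-[3,5-bis(benzyloxy)-4-methoxyphenyl]-4-methoxy-2-[2-methoxy-1-(pyrrolidin-1-yl)ethylidene]-3,5-dioxopentanoate | COCC(N1CCCC1)=C(C(=O)OC)C(=O)C(OC)C(=O)c1cc(OCc2ccccc2)c(OC)c(OCc2ccccc2)c1
F4 | step 5 | tert-butyl 3-[3,5-bis(benzyloxy)-4-methoxyphenyl]-2-methoxy-3-oxopropanoate | COC(C(=O)OC(C)(C)C)C(=O)c1cc(OCc2ccccc2)c(OC)c(OCc2ccccc2)c1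
F5 | step 5 | 6-[3,5-bis(benzyloxy)-4-methoxyphenyl]-5-methoxy-2,2-dimethyl-4H-1,3-dioxin-4-one | COC1=C(c2cc(OCc3ccccc3)c(OC)c(OCc3ccccc3)c2)OC(C)(C)OC1=O
F6 | step 5 | [3,5-bis(benzyloxy)-4-methoxybenzoyl](methoxy)ketene | COC(=C=O)C(=O)c1cc(OCc2ccccc2)c(OC)c(OCc2ccccc2)c1
F7 | step 5 | methyl 6-[3,5-bis(benzyloxy)-4-methoxyphenyl]-5-methoxy-2-(methoxymethyl)-4-oxo-2-(pyrrolidin-1-yl)-3,4-dihydro-2H-pyran-3-carboxylate | COCC1(N2CCCC2)OC(c2cc(OCc3ccccc3)c(OC)c(OCc3ccccc3)c2)=C(OC)C(=O)C1C(=O)OC
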